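| flask | starting material | second substrate | free enzyme | temperature | remark | time |
|---|---|---|---|---|---|---|
| south-east | 0.050 M | 0.60 equiv | 0.002 mol% | 37 °C | the very flask that is asked about, followed so far |  |
| north | 0.050 M | 0.60 equiv | 0.004 mol% | 43 °C | run made earlier |  |
| flask | 0.050 M | 0.600 equiv | 0.002 mol% | 37 °C |  | 30 h |

| run | time / h | target / % | starting material / % |
|---|---|---|---|
| south-east | 5.00 | 33.2 | 65.5 |
| south-east | 10.0 | 38.8 | 62.1 |
| south-east | 15.0 | 37.8 | 61.9 |
| south-east | 20.0 | 42.1 | 60.3 |
| south-east | 25.0 | 41.5 | 59.2 |
| south-east | 30.0 | 41.9 | 58.2 |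
| north | 0.833 | 25.7 | 77.4 |
| north | 1.33 | 26.7 | 75.0 |
| north | 2.50 | 27.9 | 70.7 |
| north | 4.00 | 31.4 | 68.8 |
| north | 6.00 | 32.3 | 68.0 |
| north | 10.0 | 33.6 | 66.5 |

(scatter of a reading: 1 percentage point)

- birch: at 30 h add free enzyme, 50.0% of the amount charged, then wait 10 h
- ash: at 30 h add second substrate, 100% of the amount charged, then wait 10 h
- larch: at 30 h take out 90% of the first product then present, then wait 10 h
- oak: at 30 h raise the temperature by 20 K, then wait 10 h
- elm: change nothing and wait 10 h more

- additions bring no volume worth counting
- the analysis behind the earlier runs scatters by 1 percentage point, standard deviation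
- reactions considered so far: free enzyme -> unfolded enzyme; second substrate + loaded enzyme <-> second complex; second complex -> free enzyme + target; first complex <-> loaded enzyme + first product; 2 free enzyme -> spent catalyst; starting material + free enzyme <-> first complex

- target, in percent of the starting material first charged, at 30 h
- what to do for the largest gain in target; "none" if nothing gains more than 2 percentage points (birch / ash / larch / oak / elm / none)
- target present, in percent of the starting material first charged, after oak
- target present, in percent of the starting material first charged, after elm

Early times first: what does the south-east flask do by its opening reading? By 5.00 h it has made 33.2% of target, and between then and 30.0 h it adds 8.7 percentage points.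

Has a reagent run out? No. By the last reading target implies that 30.2% of the second substrate, the limiting reagent, is left, and 58.2% of the starting material still stands.

Then I suspect that the catalyst is going. By which loss? Free enzyme can unfold singly or go to spent catalyst in pairs. The pair loss grows with c(free enzyme) squared, so it leads while c(free enzyme) is high, and control passes to unfolding at a crossing further down. While pairs lead, c(free enzyme) falls roughly as one over elapsed time, so target should climb with the logarithm of time.

What can be read from that? From the readings at 10.0 h and 30.0 h, each scattered by 1 point, I get 2.8 points: this is the tail slope S, the points of target gained per factor e of elapsed time.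

But the north flask had twice the enzyme and stands lower at 10.0 h, 33.6% against 38.8%. Why? In this picture the dose sits inside the logarithm, so doubling it is worth 2 points. The north flask was also hotter, and these two runs can't separate the two effects.

What do you commit to? Target at 30 h is the reading, 41.9%. Waiting multiplies the elapsed time by 1.33, so it adds S times the logarithm of that factor, or 0.81 points, which is less than 2 points, so I expect elm to end near 42.7%. I put oak no higher than elm, on the weak ground that the hotter north flask stands lower, though that flask differs in dose too. Fresh enzyme restarts the clock: counted as 5.00 h old, an age I take as cautious, it gains 3.1 points by this estimate. Ash, on the generous assumption that the rate follows second substrate in full, gains 3.5 points. Larch I leave unreckoned, since these runs hold no reading of first product. The two estimates lie close, 0.4 points apart, so this is a judgement: I choose birch, whose estimate is the cautious one.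

The forecast gave 41.5%, birch, 42.7% after oak and 43% after elm, saying “Heating kills the remainder quickly”.

The flask gives 41.6%, and birch is best with 5.1 points against 2.3 points for ash; oak leaves 41.6% and elm 42.2%.

    free enzyme → unfolded enzyme (k = 0.0300 h⁻¹, Ea = 237 kJ mol⁻¹)
    second substrate + loaded enzyme ⇌ second complex (K = 18.0 M⁻¹, k = 2.40 × 10⁶ M⁻¹ h⁻¹, Ea = 43.0 kJ mol⁻¹, ΔH = −35.0 kJ mol⁻¹)
    second complex → free enzyme + target (k = 1.50 × 10⁵ h⁻¹, Ea = 56.0 kJ mol⁻¹)
    first complex ⇌ loaded enzyme + first product (K = 0.0280 M, k = 6.50 × 10⁵ h⁻¹, Ea = 65.0 kJ mol⁻¹, ΔH = −41.0 kJ mol⁻¹)
    2 free enzyme → spent catalyst (k = 1.80 × 10⁶ M⁻¹ h⁻¹, Ea = 43.0 kJ mol⁻¹)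
    starting material + free enzyme ⇌ first complex (K = 8.70 M⁻¹, k = 2.00 × 10⁶ M⁻¹ h⁻¹, Ea = 40.0 kJ mol⁻¹, ΔH = −32.0 kJ mol⁻¹)
    (constants at 37 °C)

At 30.0 h, with free enzyme at 1.17% of the catalyst charged, the pair step removes it at 0.0423 h⁻¹ against 0.030 h⁻¹ for unfolding. The flask then holds 92.9% as spent catalyst and 5.22% as unfolded enzyme. The tail slope put waiting at 0.81 points, and elm gives 0.68 points. Diluting to 0.020 M at the same loading, with S held, should cost S times ln(2.50), giving 39.0%, and that neighbour flask stands at 37.3%.

The earlier runs and the new flask are calculated with made-up constants; noise was put on by code.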